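All runs were computed for substances that don't exist, and the scatter is random.

Work it by hand first. These are the flasks, the earlier readings and the questions:

all flasks: starting material 0.050 M; catalyst 3.1 mM
- elm: partner 0.090 M; protic impurity 0.0022 M; run made earlier
- maple: partner 0.090 M; protic impurity 0.022 M; run made earlier
- Friday's: partner 0.0900 M; protic impurity 0.00400 M; time 20 min
- Monday's: partner 0.0900 M; protic impurity 0.00800 M; time 20 min
- Saturday's: partner 0.0900 M; protic impurity 0.0150 M; time 20 min
- Sunday's: partner 0.0900 M; protic impurity 0.0300 M; time 20 min

- elm (time / min: target / %): 1.50: 0.4; 2.50: 1.7; 4.00: 2.9; 8.00: 6.3; 12.0: 12.1; 20.0: 20.7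
- maple (time / min: target / %): 3.00: 0.9; 6.00: 4.0; 10.0: 8.5; 12.0: 9.0; 15.0: 9.9; 20.0: 15.4

(readings scatter by 1 percentage point)

- "hardly changes" means that all values lie within two and a half points (for a concentration: within two and a half percent of the largest)

* amount of target at the end, in percent of the starting material charged for Friday's, Monday's, Saturday's, Sunday's, in this order
* how that number moves from the first to the last of them (falls all the way / rises all the way / hardly changes / falls, then rises / rises, then falls)

Turn the question round and ask what would have to be true of the given numbers for the row to hardly change. Elm and maple differ in their charge by the [protic impurity], 0.0022 M against 0.022 M. At 20.0 min elm reads 20.7% of target and maple reads 15.4%, each with a scatter of 1 percentage point. Put that gap into moles and you have the exchange rate, the moles of target lost by 20 min per mole of protic impurity added: 0.134. It is a reading from two points, and the step of the reckoning is to freeze it across the row.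

Friday's and Sunday's differ by 0.0260 M of protic impurity, so with a margin of 2.5 points the row hardly changes if the frozen exchange rate, taken without its sign, lies below 0.0481. The reading stands 2.79 times above that, and it is positive, so it points to a fall across the row. My own reckoning gives a fall of 7 points across the row. Starting from elm, that means 20.2% for Friday's and 13.3% for Sunday's.

The forecast gives 20%, 19%, 17.2% and 14%, and its shape is falls all the way, on the ground that “Nothing in the data suggests a maximum or an abrupt cut-off”. It agrees with my reckoning on the shape, but it ends higher on Sunday's than mine does.

The flasks give 19.1%, 18.4%, 17.1% and 14.2%, so the row falls all the way, by 4.9 points, which is more than the margin.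

    starting material + catalyst ⇌ catalyst + intermediate (K = 0.308, k = 0.337 /M/s)
    partner + catalyst + intermediate → catalyst + target (k = 4.24 /M²/s)
    partner + protic impurity → quenched reagent (k = 0.571 /M/s)

In Sunday's flask at 20.0 min, the protic impurity, the limiting reagent of its own quenching step, stands at 0% of its charge, with 0.0300 M of quenched reagent and 58.8% of the partner's charge left. Carried from Monday's end across the 0.00700 M step in impurity, the exchange rate puts Saturday's at 16.5%, and Saturday's flask stands at 17.1%.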